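Follow the target through the east run, which is the very flask asked about, watched so far.

- east: substrate 20 mM; reagent in the second phase 4 equiv; temperature −20 °C; the very flask that is asked about, followed so far
- flask: substrate 20 mM; reagent in the second phase 4.00 equiv; temperature −20 °C; time 2.0 h; volume of the second phase over the first 1.0

east run (percent of the substrate charged)

| time / min | target / % | substrate / % |
|---|---|---|
| 6.00 | 30.4 | 0.2 |
| 10.0 | 19.4 | 1.2 |
| 15.0 | 17.2 | 0.2 |
| 25.0 | 16.2 | 0.8 |
| 40.0 | 17.0 | 0.2 |
| 80.0 | 17.0 | 0.3 |

(readings scatter by 0.5 percentage points)

- in the second phase: reagent in the second phase; everything else is in the first
- charges count per volume of the first phase; a concentration in a rate is the amount of a species over the volume of its own phase; every rate counts per litre of the first phase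
- target taken out counts as made
- steps under discussion: substrate + reagent in the reaction phase <-> target; target <-> isomer of the product; reagent in the reaction phase <-> reagent in the second phase
- the earlier runs hold the two phases in the same ratio of volumes as the flask asked about
- additions bring no volume worth counting
- the earlier runs do not show what temperature does; that part of a forecast is a guess

- autumn: at 2.0 h add substrate, 50.0% of the amount charged, then wait 40 min
- spring: change nothing and wait 40 min more
- winter: at 2.0 h take out 90% of the target then present, then wait 40 min
- summer: at 2.0 h raise the temperature by 25 K, then wait 40 min

- target, in percent of the substrate first charged, at 2.0 h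
- the remedy with the largest gain of target, or "none" below 2 percentage points (autumn / spring / winter / summer / none)
- target present, with what was taken out counted in, in percent of the substrate first charged, after winter
- target present, with what was taken out counted in, in percent of the substrate first charged, after summer

Draw the east curve from both ends and join them. At the late end the target stops moving, so average its last readings:

level = (16.2% + 17.0% + 17.0%) / 3 = 16.7%

Call this the resting share: the part of the charged substrate standing as target once target and isomer have stopped trading, at one fixed temperature (thermodynamic control).

At the early end the target starts from nothing and reads 30.4% at 6.00 min, a mean climb of 0.0507 /min of the charge, with substrate already down to 0.2%. Count what is neither as isomer: it reads 69.4%, more than the target, so the two curves crossed before that reading.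

Now join the ends through the excess over the level:

excess at 6.00 min = 14 percentage points
excess at 10.0 min = 2.7 points
half-life of the excess = 1.70 min

This half-life is a reading, and it is far shorter than the 2.0 h. So the knee comes near 15.0 min, where the excess of 0.47 points stands against a scatter of 0.5 points. Because the 40 min wait also exceeds that half-life, reckon each remedy at rest, with target equal to the share of the pool:

now = 16.7%
autumn: pool up by 50.0%, target 25.1%
winter: 15.1% taken out, then 29.3% counted

Spring adds nothing. The readings hold no share for a warmer flask, so leave summer open and commit to winter, a gain of 13 points.

The forecast gives 17% (16.4% to 17.5%), winter as best, 29.7% after winter, and 19% after summer (14% to 26%), saying “the equilibrium shift is unknown”. Its winter stands a little above mine.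

The flask gives 16.3% at 2.0 h, and summer gains most, 70 points against 12 points for winter. substrate + reagent in the reaction phase ⇌ target (K = 1000 /M, k = 0.460 /M/s, Ea = 47.0 kJ/mol, ΔH = 22.0 kJ/mol); target ⇌ isomer of the product (K = 5.10, k = 0.00500 /s, Ea = 76.0 kJ/mol, ΔH = −82.0 kJ/mol); reagent in the reaction phase ⇌ reagent in the second phase, rate k3*([reagent in the reaction phase] - [reagent in the second phase]/K3) per volume of the first phase (partition coefficient = 0.440, kL = 0.0340 /s); (constants at −20 °C)

Winter ends at 28.6%, where the share of 16.7% reckoned 29.3%; summer ends at 86.0%, against the forecast's 19%. A neighbour flask kept at 5 °C, the temperature summer reaches, ends with target 86.0% and isomer 13.2%, so its target share of the charge is 86.0%, which is 5.15 times the carried one. The flask asked about has come to rest: the two-way half-life of target and isomer by their own step is 1.93 min, and at 1200 min the target reads 16.3%, a change of 0 points.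

(Readings and results are calculated with constants of no real substance.)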